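**Strategy.** The synthesis rests on cutting the C2–C3 bond of pyranone ring C. C2 is at once benzylic to ring B and bonded to the ring oxygen O1, so in an aryl benzyl ether its two C–H bonds are the most hydridic in the molecule and sit 1,6 to C3. A chiral dirhodium carbene generated at C3 from a diazomethyl ketone on ring A inserts into one of these enantiotopic C–H bonds, closing ring C and setting the C2 stereocentre in a single operation. The precursor is a fully silylated 2-(arylmethoxy)aryl diazomethyl ketone that already carries both prenyl groups, assembled by Mitsunobu union of a ring A acetophenone with a ring B benzyl alcohol.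

Key step: step 9

Remarks: TBS is tert-butyldimethylsilyl, TBSO the corresponding silyloxy group, and prenyl is 3-methylbut-2-enyl. The Rh2(BSP)4 enantiomer that delivers the (2S) product is the one used.

Step 1
Reactants: 1 2,4,6-trihydroxyacetophenone
Product: 2 1-[2,4-bis(TBSO)-6-hydroxyphenyl]ethanone
Conditions: TBSCl (2.1 equiv), imidazole, DMF, 0 °C to rt
Reagents that add atoms: tert-butyldimethylsilyl chloride, CC(C)(C)[Si](C)(C)Cl
Why: Silylation of phenols with a silyl chloride and imidazole: the para hydroxyl and one ortho hydroxyl react, whereas the last hydroxyl stays locked in the hydrogen bond to the acetyl carbonyl, so the reaction should stop at the bis-silyl ether.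

Step 2
Reactants: 2 1-[2,4-bis(TBSO)-6-hydroxyphenyl]ethanone; 3 3-methylbut-2-en-1-ol
Product: 4 1-[2,4-bis(TBSO)-6-(3-methylbut-2-enyloxy)phenyl]ethanone
Conditions: PPh3, DIAD, THF, 0 °C to rt
Reagents that add atoms: none
Why: Mitsunobu etherification: the hydrogen-bonded phenol is acidic enough to serve as pronucleophile and is alkylated at the primary carbon of the allylic alcohol under neutral conditions that leave the silyl ethers untouched.

Step 3
Reactants: 4 1-[2,4-bis(TBSO)-6-(3-methylbut-2-enyloxy)phenyl]ethanone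
Product: 7 1-[2,4-bis(TBSO)-6-hydroxy-3-(3-methylbut-2-enyl)phenyl]ethanone, via ortho-dienone 5 (not isolated), via para-dienone 6 (not isolated)
Conditions: Eu(fod)3 (10 mol%), CHCl3, 60 °C
Reagents that add atoms: none
Why: Europium-catalysed tandem aromatic Claisen–Cope (para-Claisen) rearrangement: chelation of Eu(fod)3 by the acetyl and ether oxygens triggers the [3,3] shift to the free ortho carbon (dienone 5), a second [3,3] shift carries the group, now as a normal prenyl unit, to the para carbon between the two silyloxy groups (dienone 6), and enolisation gives the phenol whose free hydroxyl is the future O1.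

Step 4
Reactants: 8 3-bromo-4,5-dihydroxybenzaldehyde
Product: 9 3-bromo-4,5-bis(TBSO)benzaldehyde
Conditions: TBSCl (2.2 equiv), imidazole, DMF, rt
Reagents that add atoms: tert-butyldimethylsilyl chloride, CC(C)(C)[Si](C)(C)Cl
Why: Silylation of both catechol hydroxyls with a silyl chloride and imidazole, which masks them for the coupling and carbene steps and allows one global fluoride deprotection at the end.

Step 5
Reactants: 9 3-bromo-4,5-bis(TBSO)benzaldehyde
Product: 10 3,4-bis(TBSO)-5-(3-methylbut-2-enyl)benzaldehyde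
Conditions: Bu3SnCH2CH=CMe2, Pd(PPh3)4 (5 mol%), DMF, 90 °C
Reagents that add atoms: tributyl(3-methylbut-2-en-1-yl)stannane, CCCC[Sn](CCCC)(CCCC)CC=C(C)C
Why: Stille cross-coupling: zerovalent palladium inserts into the aryl–bromine bond, the prenyl group is transferred from tin and reductive elimination at the unsubstituted allyl terminus should give the linear prenyl arene, the aldehyde and silyl ethers being inert under these neutral conditions.

Step 6
Reactants: 10 3,4-bis(TBSO)-5-(3-methylbut-2-enyl)benzaldehyde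
Product: 11 [3,4-bis(TBSO)-5-(3-methylbut-2-enyl)phenyl]methanol
Conditions: NaBH4, THF/MeOH (10:1), 0 °C
Reagents that add atoms: none
Why: Hydride reduction of the aldehyde with NaBH4, run briefly and cold so that the aryl silyl ethers survive the weakly basic medium.

Step 7
Reactants: 7 1-[2,4-bis(TBSO)-6-hydroxy-3-(3-methylbut-2-enyl)phenyl]ethanone; 11 [3,4-bis(TBSO)-5-(3-methylbut-2-enyl)phenyl]methanol
Product: 12 1-[6-{[3,4-bis(TBSO)-5-(3-methylbut-2-enyl)phenyl]methoxy}-2,4-bis(TBSO)-3-(3-methylbut-2-enyl)phenyl]ethanone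
Conditions: PPh3, DIAD, THF, 0 °C to rt
Reagents that add atoms: none
Why: Mitsunobu etherification: the only free hydroxyl of 7, the chelated phenol that becomes O1, is alkylated by the electron-rich primary benzylic alcohol 11 under neutral conditions, which avoids base-induced silyl transfer and an unstable benzylic halide.

Step 8
Reactants: 12 1-[6-{[3,4-bis(TBSO)-5-(3-methylbut-2-enyl)phenyl]methoxy}-2,4-bis(TBSO)-3-(3-methylbut-2-enyl)phenyl]ethanone
Product: 14 2-diazo-1-[6-{[3,4-bis(TBSO)-5-(3-methylbut-2-enyl)phenyl]methoxy}-2,4-bis(TBSO)-3-(3-methylbut-2-enyl)phenyl]ethanone, via trifluoroacetyl ketone 13 (not isolated)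
Conditions: LiN(SiMe3)2, THF, −78 °C; CF3CO2CH2CF3, −78 °C; aq. HCl work-up; then MsN3, Et3N, H2O (1 equiv), MeCN, rt
Reagents that add atoms: methanesulfonyl azide, CS(=O)(=O)N=[N+]=[N-] (the two diazo nitrogens of 14); 2,2,2-trifluoroethyl trifluoroacetate, O=C(OCC(F)(F)F)C(F)(F)F (the trifluoroacetyl group of 13, lost again on the way to 14)
Why: Detrifluoroacetylative diazo transfer (a Regitz-type diazo transfer with a temporary activating group): Claisen trifluoroacetylation of the kinetically formed lithium enolate gives 1,3-diketone 13, which accepts the diazo group from the sulfonyl azide and sheds the trifluoroacetyl group as the N-acylsulfonamide, the low temperature and short enolate lifetime serving to outrun silyl migration from the neighbouring silyloxy group.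

Step 9
Reactants: 14 2-diazo-1-[6-{[3,4-bis(TBSO)-5-(3-methylbut-2-enyl)phenyl]methoxy}-2,4-bis(TBSO)-3-(3-methylbut-2-enyl)phenyl]ethanone
Product: 15 (2S)-5,7-bis(TBSO)-2-[3,4-bis(TBSO)-5-(3-methylbut-2-enyl)phenyl]-6-(3-methylbut-2-enyl)chroman-4-one
Conditions: Rh2(BSP)4 (dirhodium tetrakis[N-(benzenesulfonyl)prolinate], 2 mol%, in the antipode that leads to (2S)-15), CH2Cl2, 14 added by syringe pump (final 0.005 M), 0 °C to rt
Reagents that add atoms: none
Why: Rh2(BSP)4 expels N2 from 14 to give an electrophilic rhodium-bound carbene at C3, which inserts through a concerted, asynchronous three-centre transition state (hydride-like transfer from C2 with simultaneous C–C bond formation) into one C–H bond of the OCH2Ar methylene, forming the C2–C3 bond. The closest known reaction type is the dirhodium-carboxylate-catalysed intramolecular C–H insertion of 2-alkoxyaryl α-diazoketones to chroman-4-ones, which has enantioselective precedent with N-sulfonylprolinate ligands. Ring C (O1–C2–C3–C4–C4a–C8a) is closed by a 1,6-C–H insertion through a six-membered cyclic transition state. The C2 stereocentre is set by the chiral prolinate ligand sphere, which distinguishes the two enantiotopic benzylic hydrogens, so it is purely catalyst-controlled. The step needs chemoselectivity for this methylene over attack of O1 on the carbene (oxonium ylide, [1,2]-benzyl shift), over cyclopropanation of the prenyl olefins and over insertion elsewhere; the substrate secures it because the methylene is activated both by O1 and by the para-silyloxyaryl group and is the only sp3 C–H next to oxygen within reach, the silyl ethers carry no α-oxy C–H bond, and the ring A prenyl group, meta to the acyl-bearing carbon, cannot reach the carbene. A carboxylate catalyst in a non-coordinating solvent favours insertion over ylide formation, and slow addition at high dilution suppresses bimolecular cyclopropanation and carbene dimerisation.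

Step 10
Reactants: 15 (2S)-5,7-bis(TBSO)-2-[3,4-bis(TBSO)-5-(3-methylbut-2-enyl)phenyl]-6-(3-methylbut-2-enyl)chroman-4-one
Product: 16 (2S)-2-[3,4-dihydroxy-5-(3-methylbut-2-enyl)phenyl]-5,7-dihydroxy-6-(3-methylbut-2-enyl)chroman-4-one
Conditions: TBAF (4.5 equiv), AcOH (6 equiv), THF, 0 °C to rt
Reagents that add atoms: none
Why: Fluoride-mediated cleavage of the four aryl silyl ethers, buffered with acetic acid so that each phenol is released in protonated form and neither base-induced ring opening of the flavanone to the chalcone (which would racemise C2) nor acid-induced cyclisation of the ortho-prenyl phenols can intervene.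

**Compound list**

1 | 2,4,6-trihydroxyacetophenone | CC(=O)c1c(O)cc(O)cc1O | starting material
2 | 1-[2,4-bis(tert-butyldimethylsilyloxy)-6-hydroxyphenyl]ethanone | CC(=O)c1c(O)cc(O[Si](C)(C)C(C)(C)C)cc1O[Si](C)(C)C(C)(C)C | intermediate
3 | 3-methylbut-2-en-1-ol (prenyl alcohol) | CC(C)=CCO | starting material
4 | 1-[2,4-bis(tert-butyldimethylsilyloxy)-6-(3-methylbut-2-enyloxy)phenyl]ethanone | CC(=O)c1c(OCC=C(C)C)cc(O[Si](C)(C)C(C)(C)C)cc1O[Si](C)(C)C(C)(C)C | intermediate
5 | 2-acetyl-3,5-bis(tert-butyldimethylsilyloxy)-6-(2-methylbut-3-en-2-yl)cyclohexa-2,4-dien-1-one (ortho-dienone, racemic) | CC(=O)C1=C(O[Si](C)(C)C(C)(C)C)C=C(O[Si](C)(C)C(C)(C)C)C(C(C)(C)C=C)C1=O | intermediate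
6 | 2-acetyl-3,5-bis(tert-butyldimethylsilyloxy)-4-(3-methylbut-2-enyl)cyclohexa-2,5-dien-1-one (para-dienone) | CC(=O)C1=C(O[Si](C)(C)C(C)(C)C)C(CC=C(C)C)C(O[Si](C)(C)C(C)(C)C)=CC1=O | intermediate
7 | 1-[2,4-bis(tert-butyldimethylsilyloxy)-6-hydroxy-3-(3-methylbut-2-enyl)phenyl]ethanone | CC(=O)c1c(O)cc(O[Si](C)(C)C(C)(C)C)c(CC=C(C)C)c1O[Si](C)(C)C(C)(C)C | intermediate
8 | 3-bromo-4,5-dihydroxybenzaldehyde | O=Cc1cc(O)c(O)c(Br)c1 | starting material
9 | 3-bromo-4,5-bis(tert-butyldimethylsilyloxy)benzaldehyde | O=Cc1cc(O[Si](C)(C)C(C)(C)C)c(O[Si](C)(C)C(C)(C)C)c(Br)c1 | intermediate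
10 | 3,4-bis(tert-butyldimethylsilyloxy)-5-(3-methylbut-2-enyl)benzaldehyde | O=Cc1cc(O[Si](C)(C)C(C)(C)C)c(O[Si](C)(C)C(C)(C)C)c(CC=C(C)C)c1 | intermediate
11 | [3,4-bis(tert-butyldimethylsilyloxy)-5-(3-methylbut-2-enyl)phenyl]methanol | OCc1cc(O[Si](C)(C)C(C)(C)C)c(O[Si](C)(C)C(C)(C)C)c(CC=C(C)C)c1 | intermediate
12 | 1-[6-{[3,4-bis(tert-butyldimethylsilyloxy)-5-(3-methylbut-2-enyl)phenyl]methoxy}-2,4-bis(tert-butyldimethylsilyloxy)-3-(3-methylbut-2-enyl)phenyl]ethanone | CC(=O)c1c(OCc2cc(O[Si](C)(C)C(C)(C)C)c(O[Si](C)(C)C(C)(C)C)c(CC=C(C)C)c2)cc(O[Si](C)(C)C(C)(C)C)c(CC=C(C)C)c1O[Si](C)(C)C(C)(C)C | intermediate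
13 | 1-[6-{[3,4-bis(tert-butyldimethylsilyloxy)-5-(3-methylbut-2-enyl)phenyl]methoxy}-2,4-bis(tert-butyldimethylsilyloxy)-3-(3-methylbut-2-enyl)phenyl]-4,4,4-trifluorobutane-1,3-dione | O=C(CC(=O)C(F)(F)F)c1c(OCc2cc(O[Si](C)(C)C(C)(C)C)c(O[Si](C)(C)C(C)(C)C)c(CC=C(C)C)c2)cc(O[Si](C)(C)C(C)(C)C)c(CC=C(C)C)c1O[Si](C)(C)C(C)(C)C | intermediate
14 | 2-diazo-1-[6-{[3,4-bis(tert-butyldimethylsilyloxy)-5-(3-methylbut-2-enyl)phenyl]methoxy}-2,4-bis(tert-butyldimethylsilyloxy)-3-(3-methylbut-2-enyl)phenyl]ethanone | [N-]=[N+]=CC(=O)c1c(OCc2cc(O[Si](C)(C)C(C)(C)C)c(O[Si](C)(C)C(C)(C)C)c(CC=C(C)C)c2)cc(O[Si](C)(C)C(C)(C)C)c(CC=C(C)C)c1O[Si](C)(C)C(C)(C)C | intermediate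
15 | (2S)-5,7-bis(tert-butyldimethylsilyloxy)-2-[3,4-bis(tert-butyldimethylsilyloxy)-5-(3-methylbut-2-enyl)phenyl]-6-(3-methylbut-2-enyl)chroman-4-one | CC(C)=CCc1cc([C@@H]2CC(=O)c3c(cc(O[Si](C)(C)C(C)(C)C)c(CC=C(C)C)c3O[Si](C)(C)C(C)(C)C)O2)cc(O[Si](C)(C)C(C)(C)C)c1O[Si](C)(C)C(C)(C)C | intermediate
16 | (2S)-2-[3,4-dihydroxy-5-(3-methylbut-2-enyl)phenyl]-5,7-dihydroxy-6-(3-methylbut-2-enyl)chroman-4-one | CC(C)=CCc1cc([C@@H]2CC(=O)c3c(cc(O)c(CC=C(C)C)c3O)O2)cc(O)c1O | target

**Totals**

Total step count: 10.
Longest linear sequence: 7 steps (steps 1, 2, 3, 7, 8, 9, 10; the ring B branch, steps 4, 5, 6, 7, 8, 9, 10, is equally long).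

**Steps most likely to fail**

1. Step 9. The acceptor-only carbene may discriminate poorly between the two enantiotopic benzylic hydrogens, eroding the enantiomeric excess. Part of it may also be captured by the lone pair of O1, giving an oxonium ylide that undergoes a [1,2]-benzyl shift. The fallback decouples ring closure from stereocontrol and sets out from 14. The same C2–C3 bond is closed with achiral Rh2(OAc)4 in CH2Cl2 under high dilution, a catalyst chosen only for chemoselective insertion, to give racemic 5,7-bis(TBSO)-2-[3,4-bis(TBSO)-5-prenylphenyl]-6-prenylchroman-4-one F1. This is resolved kinetically by asymmetric transfer hydrogenation with RuCl(p-cymene)[(R,R)-TsDPEN] and HCO2H/Et3N in EtOAc. The (2R)-enantiomer should be reduced faster, from the face anti to the C2 aryl group, to the cis-(2R,4R)-flavan-4-ol F2. The (2S)-ketone should remain and is separated by chromatography, rejoining the route at 15.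

2. Step 8. Silyl migration from the ortho silyloxy oxygen to the enolate oxygen, or incomplete acylation of the hindered di-ortho-substituted enolate, may divert the material before diazo transfer. The fallback avoids a free metal enolate and sets out from 12. Soft enolisation with Me3SiOTf/Et3N in CH2Cl2 at 0 °C should give the trimethylsilyl enol ether F3. Bromination with NBS in THF at −78 °C should give the α-bromoketone F4. N,N'-ditosylhydrazine with DBU in THF at 0 °C (N-alkylation, then twofold loss of sulfinate) should convert it into the diazoketone, rejoining the route at 14.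

3. Step 5. The prenyl group may be transferred through its tertiary terminus, giving the 1,1-dimethylallyl isomer, and oxidative addition beside the bulky silyloxy group may be sluggish. The fallback builds the prenyl group in two stages and sets out from 9. Stille coupling with allyltributylstannane and Pd(PPh3)4, which has no regiochemical ambiguity, should give 3-allyl-4,5-bis(TBSO)benzaldehyde F5. Olefin cross-metathesis with excess 2-methyl-2-butene and second-generation Grubbs catalyst in CH2Cl2 should convert the allyl into the prenyl group, rejoining the route at 10.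

**Further compounds**

F1 | step 9 | racemic 5,7-bis(tert-butyldimethylsilyloxy)-2-[3,4-bis(tert-butyldimethylsilyloxy)-5-(3-methylbut-2-enyl)phenyl]-6-(3-methylbut-2-enyl)chroman-4-one | CC(C)=CCc1cc(C2CC(=O)c3c(cc(O[Si](C)(C)C(C)(C)C)c(CC=C(C)C)c3O[Si](C)(C)C(C)(C)C)O2)cc(O[Si](C)(C)C(C)(C)C)c1O[Si](C)(C)C(C)(C)C
F2 | step 9 | (2R,4R)-5,7-bis(tert-butyldimethylsilyloxy)-2-[3,4-bis(tert-butyldimethylsilyloxy)-5-(3-methylbut-2-enyl)phenyl]-6-(3-methylbut-2-enyl)chroman-4-ol (cis) | CC(C)=CCc1cc([C@H]2C[C@@H](O)c3c(cc(O[Si](C)(C)C(C)(C)C)c(CC=C(C)C)c3O[Si](C)(C)C(C)(C)C)O2)cc(O[Si](C)(C)C(C)(C)C)c1O[Si](C)(C)C(C)(C)C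
F3 | step 8 | trimethylsilyl enol ether of 12, {1-[6-{[3,4-bis(tert-butyldimethylsilyloxy)-5-(3-methylbut-2-enyl)phenyl]methoxy}-2,4-bis(tert-butyldimethylsilyloxy)-3-(3-methylbut-2-enyl)phenyl]ethenyloxy}trimethylsilane | C=C(O[Si](C)(C)C)c1c(OCc2cc(O[Si](C)(C)C(C)(C)C)c(O[Si](C)(C)C(C)(C)C)c(CC=C(C)C)c2)cc(O[Si](C)(C)C(C)(C)C)c(CC=C(C)C)c1O[Si](C)(C)C(C)(C)C
F4 | step 8 | 2-bromo-1-[6-{[3,4-bis(tert-butyldimethylsilyloxy)-5-(3-methylbut-2-enyl)phenyl]methoxy}-2,4-bis(tert-butyldimethylsilyloxy)-3-(3-methylbut-2-enyl)phenyl]ethanone | O=C(CBr)c1c(OCc2cc(O[Si](C)(C)C(C)(C)C)c(O[Si](C)(C)C(C)(C)C)c(CC=C(C)C)c2)cc(O[Si](C)(C)C(C)(C)C)c(CC=C(C)C)c1O[Si](C)(C)C(C)(C)C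
F5 | step 5 | 3-allyl-4,5-bis(tert-butyldimethylsilyloxy)benzaldehyde | O=Cc1cc(O[Si](C)(C)C(C)(C)C)c(O[Si](C)(C)C(C)(C)C)c(CC=C)c1
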